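**Plan**

- Numbering: O1, C2 (aryl), C3 (methyl), C3a, C4–C7, C7a; ring A is the benzene ring, ring B the dihydrofuran. Ring A carries O1 (on C7a) and the C7 oxygen on neighbouring carbons, next to an unsubstituted C6. This is the pattern left when a 2-furylethyl ethynyl ether is cycloisomerised to a 2,3-dihydrobenzofuran-7-ol.
- Retrosynthesis: cut the propenyl C=C back to a C5 hydroxymethyl handle; cut C3a–C7a and C6–C7 together, which unfolds ring A to a furan and ring B to an ethynyl ether; cut the O–C(sp) bond to a secondary alcohol; cut the C3–furan bond to a propiophenone and a bromofuran.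
- Forward: the chain is joined by Pd-catalysed α-arylation, the ketone is hydrogenated, the alcohol is turned into the ynol ether, and one gold-catalysed step closes ring B and builds ring A. O-Methylation and side-chain adjustment finish the route.
- Stereochemistry: C2 and C3 are set together by a dynamic kinetic Noyori hydrogenation (catalyst control at the carbinol, matched Felkin–Anh preference at the methyl-bearing carbon). The gold step does not touch them. The E alkene comes from a Julia–Kocienski olefination.

Key step: step 6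

Assumption: the bromofuroic acid starting material is bought as a catalogue compound, and the secondary ethynyl ether is treated as thermally labile (loss of ketene), so it is filtered cold and used at once.

**Route**

Step 1
Reactants: 1 5-bromofuran-3-carboxylic acid
Product: 2 (5-bromofuran-3-yl)methanol
Conditions: BH3·THF, THF, 0 °C to rt; H2O work-up
Reagents that add atoms: none
Why: Borane reduction of a carboxylic acid proceeds through the acyloxyborane faster than borane touches the C–Br bond or the furan ring, so the bromofuryl carbinol should form cleanly.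

Step 2
Reactants: 2 (5-bromofuran-3-yl)methanol
Product: 3 [(5-bromofuran-3-yl)methoxy](tert-butyl)dimethylsilane
Conditions: TBSCl, imidazole, CH2Cl2, 0 °C to rt
Reagents that add atoms: tert-butyldimethylsilyl chloride, CC(C)(C)[Si](C)(C)Cl
Why: Imidazole-promoted silylation of a primary alcohol (silyl ether protection) gives an ether that should tolerate the alkoxide, hydride and organolithium bases and the neutral gold catalyst of the later steps.

Step 3
Reactants: 3 [(5-bromofuran-3-yl)methoxy](tert-butyl)dimethylsilane; 4 1-(3,4,5-trimethoxyphenyl)propan-1-one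
Product: 5 rac-2-[4-({[tert-butyl(dimethyl)silyl]oxy}methyl)furan-2-yl]-1-(3,4,5-trimethoxyphenyl)propan-1-one
Conditions: Pd(OAc)2 (2 mol %), XPhos (4 mol %), NaOtBu, toluene, 70 °C
Reagents that add atoms: none
Why: In this palladium-catalysed ketone α-arylation (Buchwald–Hartwig type), zerovalent palladium formed in situ inserts into the furyl C–Br bond, the sodium enolate of 4 displaces bromide on palladium and the bulky XPhos ligand drives C–C reductive elimination, while the tertiary, more acidic product rests as its enolate and resists a second arylation; the new stereocentre is racemic at this stage.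

Step 4
Reactants: 5 rac-2-[4-({[tert-butyl(dimethyl)silyl]oxy}methyl)furan-2-yl]-1-(3,4,5-trimethoxyphenyl)propan-1-one
Product: 6 (1R,2S)-2-[4-({[tert-butyl(dimethyl)silyl]oxy}methyl)furan-2-yl]-1-(3,4,5-trimethoxyphenyl)propan-1-ol
Conditions: RuCl2[(S)-xylbinap][(S)-daipen] (0.5 mol %), t-BuOK (10 mol %), H2 (8 atm), i-PrOH, 25 °C
Reagents that add atoms: none
Why: In this Noyori asymmetric hydrogenation with dynamic kinetic resolution, t-BuOK epimerises the acidic α-furyl stereocentre faster than the ketone is reduced, the (S)-xylbinap/(S)-daipen ruthenium hydride adds to the carbonyl face that gives the R carbinol (the sense it shows with simple aryl ketones) and reduces fastest the ketone enantiomer for which this is also the Felkin–Anh face, so C1 is set by the catalyst and C2 by the matched substrate preference, which should give the (1R,2S) alcohol with hydroxyl and furyl syn along the propanol chain.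

Step 5
Reactants: 6 (1R,2S)-2-[4-({[tert-butyl(dimethyl)silyl]oxy}methyl)furan-2-yl]-1-(3,4,5-trimethoxyphenyl)propan-1-ol; 7 trichloroethylene
Product: 11 tert-butyl({5-[(1R,2S)-1-(ethynyloxy)-1-(3,4,5-trimethoxyphenyl)propan-2-yl]furan-3-yl}methoxy)dimethylsilane, via dichlorovinyl ether 8 (not isolated), via chloroethynyl ether 9 (not isolated), via lithium acetylide 10 (not isolated)
Conditions: KH, THF, 0 °C; then 7, −50 °C to rt; then n-BuLi, −78 °C; MeOH, −78 °C; cold filtration through basic alumina
Reagents that add atoms: none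
Why: In this one-flask Greene-type ynol ether synthesis the potassium alkoxide of 6 adds anti to dichloroacetylene released from 7, n-BuLi then eliminates HCl to the chloroalkyne and exchanges its chlorine for lithium at a temperature where furan lithiation is slow, and protonation of the acetylide gives the terminal ynol ether with both stereocentres untouched because only the O–H bond of 6 is engaged.

Step 6
Reactants: 11 tert-butyl({5-[(1R,2S)-1-(ethynyloxy)-1-(3,4,5-trimethoxyphenyl)propan-2-yl]furan-3-yl}methoxy)dimethylsilane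
Product: 13 (2R,3R)-5-({[tert-butyl(dimethyl)silyl]oxy}methyl)-3-methyl-2-(3,4,5-trimethoxyphenyl)-2,3-dihydro-1-benzofuran-7-ol, via arene oxide 12 (not isolated)
Conditions: Ph3PAuNTf2 (2 mol %), dry CH2Cl2, 4 Å MS, 0 °C to rt
Reagents that add atoms: none
Why: Cationic monovalent gold binds the ynol ether, which reacts as a gold-bound ketene oxonium and is electrophilic at the oxygen-bearing carbon; the tethered furan carbon attacks there to give a spiro cyclopropyl gold carbene, whose furan C–O bond breaks to a (Z)-dienal carbene. The aldehyde oxygen adds to the carbene carbon and releases the catalyst, and the oxepine formed tautomerises to arene oxide 12, which opens and aromatises to the phenol. The closest known reaction is the gold-catalysed furan–yne phenol synthesis (Hashmi phenol synthesis), which is documented for alkynyl ether tethers and gives 2,3-dihydrobenzofuran-7-ols. Ring B closes by 5-exo-dig attack (bond C3a–C7a) and ring A by 6π electrocyclisation of the oxepine (bond C6–C7). No stereocentre is created; C2 and C3 lie on the tether and are carried over unchanged from 11. The step needs the hydroxyl at C7 and the side chain at C5: O1 on C7a stabilises the cation formed when the C6–O bond of the oxide breaks, so the oxygen stays on C7, and the furan 4-substituent maps onto C5.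

Step 7
Reactants: 13 (2R,3R)-5-({[tert-butyl(dimethyl)silyl]oxy}methyl)-3-methyl-2-(3,4,5-trimethoxyphenyl)-2,3-dihydro-1-benzofuran-7-ol
Product: 14 tert-butyl{[(2R,3R)-7-methoxy-3-methyl-2-(3,4,5-trimethoxyphenyl)-2,3-dihydro-1-benzofuran-5-yl]methoxy}dimethylsilane
Conditions: MeI, K2CO3, acetone, rt
Reagents that add atoms: iodomethane, CI
Why: In this Williamson ether synthesis K2CO3 deprotonates only the phenol and the phenoxide is methylated by MeI in an SN2 step that leaves the silyl ether and both stereocentres alone.

Step 8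
Reactants: 14 tert-butyl{[(2R,3R)-7-methoxy-3-methyl-2-(3,4,5-trimethoxyphenyl)-2,3-dihydro-1-benzofuran-5-yl]methoxy}dimethylsilane
Product: 15 [(2R,3R)-7-methoxy-3-methyl-2-(3,4,5-trimethoxyphenyl)-2,3-dihydro-1-benzofuran-5-yl]methanol
Conditions: Bu4NF, THF, 0 °C to rt
Reagents that add atoms: none
Why: Fluoride-induced desilylation, driven by the strength of the Si–F bond, frees the benzylic alcohol under non-acidic conditions that cannot ionise the C2 benzylic ether.

Step 9
Reactants: 15 [(2R,3R)-7-methoxy-3-methyl-2-(3,4,5-trimethoxyphenyl)-2,3-dihydro-1-benzofuran-5-yl]methanol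
Product: 16 (2R,3R)-7-methoxy-3-methyl-2-(3,4,5-trimethoxyphenyl)-2,3-dihydro-1-benzofuran-5-carbaldehyde
Conditions: activated MnO2, CH2Cl2, rt
Reagents that add atoms: none
Why: Activated MnO2 oxidation of a benzylic alcohol stops at the aldehyde and, being a mild surface oxidation, should not dehydrogenate the dihydrofuran ring or attack the electron-rich arenes.

Step 10
Reactants: 16 (2R,3R)-7-methoxy-3-methyl-2-(3,4,5-trimethoxyphenyl)-2,3-dihydro-1-benzofuran-5-carbaldehyde; 17 5-(ethanesulfonyl)-1-phenyl-1H-tetrazole
Product: 18 (2R,3R)-7-methoxy-3-methyl-5-[(1E)-prop-1-en-1-yl]-2-(3,4,5-trimethoxyphenyl)-2,3-dihydro-1-benzofuran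
Conditions: KN(SiMe3)2 added to 16 and 17, DME, −60 °C to rt
Reagents that add atoms: none
Why: In this Julia–Kocienski olefination the potassium sulfonyl carbanion of 17 adds to the aldehyde, the phenyltetrazolyl group moves to oxygen by a Smiles rearrangement and antiperiplanar loss of SO2 and the tetrazololate forms the alkene, the potassium counter-ion in DME favouring the anti adduct and hence the (E)-propenyl group, while the non-acidic C2 and C3 centres are not affected.

**Compound list**

1 | 5-bromofuran-3-carboxylic acid | OC(=O)c1coc(Br)c1 | starting material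
2 | (5-bromofuran-3-yl)methanol | OCc1coc(Br)c1 | intermediate
3 | [(5-bromofuran-3-yl)methoxy](tert-butyl)dimethylsilane | CC(C)(C)[Si](C)(C)OCc1coc(Br)c1 | intermediate
4 | 1-(3,4,5-trimethoxyphenyl)propan-1-one | CCC(=O)c1cc(OC)c(OC)c(OC)c1 | starting material
5 | rac-2-[4-({[tert-butyl(dimethyl)silyl]oxy}methyl)furan-2-yl]-1-(3,4,5-trimethoxyphenyl)propan-1-one | CC(c1cc(CO[Si](C)(C)C(C)(C)C)co1)C(=O)c1cc(OC)c(OC)c(OC)c1 | intermediate
6 | (1R,2S)-2-[4-({[tert-butyl(dimethyl)silyl]oxy}methyl)furan-2-yl]-1-(3,4,5-trimethoxyphenyl)propan-1-ol | C[C@H](c1cc(CO[Si](C)(C)C(C)(C)C)co1)[C@@H](O)c1cc(OC)c(OC)c(OC)c1 | intermediate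
7 | trichloroethylene | ClC=C(Cl)Cl | starting material
8 | tert-butyl({5-[(1R,2S)-1-{[(E)-1,2-dichloroethenyl]oxy}-1-(3,4,5-trimethoxyphenyl)propan-2-yl]furan-3-yl}methoxy)dimethylsilane (dichlorovinyl ether, not isolated) | C[C@H](c1cc(CO[Si](C)(C)C(C)(C)C)co1)[C@@H](O/C(Cl)=C\Cl)c1cc(OC)c(OC)c(OC)c1 | intermediate
9 | tert-butyl({5-[(1R,2S)-1-[(chloroethynyl)oxy]-1-(3,4,5-trimethoxyphenyl)propan-2-yl]furan-3-yl}methoxy)dimethylsilane (chloroethynyl ether, not isolated) | C[C@H](c1cc(CO[Si](C)(C)C(C)(C)C)co1)[C@@H](OC#CCl)c1cc(OC)c(OC)c(OC)c1 | intermediate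
10 | lithium 2-{[(1R,2S)-2-[4-({[tert-butyl(dimethyl)silyl]oxy}methyl)furan-2-yl]-1-(3,4,5-trimethoxyphenyl)propyl]oxy}ethyn-1-ide (lithium acetylide, not isolated) | C[C@H](c1cc(CO[Si](C)(C)C(C)(C)C)co1)[C@@H](OC#C[Li])c1cc(OC)c(OC)c(OC)c1 | intermediate
11 | tert-butyl({5-[(1R,2S)-1-(ethynyloxy)-1-(3,4,5-trimethoxyphenyl)propan-2-yl]furan-3-yl}methoxy)dimethylsilane | C[C@H](c1cc(CO[Si](C)(C)C(C)(C)C)co1)[C@@H](OC#C)c1cc(OC)c(OC)c(OC)c1 | intermediate
12 | (2R,3R)-5-({[tert-butyl(dimethyl)silyl]oxy}methyl)-6,7-epoxy-3-methyl-2-(3,4,5-trimethoxyphenyl)-2,3,6,7-tetrahydro-1-benzofuran (arene oxide, oxirane face not defined, in equilibrium with its oxepine, not isolated) | CC(C)(C)[Si](C)(C)OCC1=CC2=C(C3OC13)O[C@@H](c1cc(OC)c(OC)c(OC)c1)[C@@H]2C | intermediate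
13 | (2R,3R)-5-({[tert-butyl(dimethyl)silyl]oxy}methyl)-3-methyl-2-(3,4,5-trimethoxyphenyl)-2,3-dihydro-1-benzofuran-7-ol | CC(C)(C)[Si](C)(C)OCc1cc(O)c2c(c1)[C@@H](C)[C@H](c1cc(OC)c(OC)c(OC)c1)O2 | intermediate
14 | tert-butyl{[(2R,3R)-7-methoxy-3-methyl-2-(3,4,5-trimethoxyphenyl)-2,3-dihydro-1-benzofuran-5-yl]methoxy}dimethylsilane | CC(C)(C)[Si](C)(C)OCc1cc(OC)c2c(c1)[C@@H](C)[C@H](c1cc(OC)c(OC)c(OC)c1)O2 | intermediate
15 | [(2R,3R)-7-methoxy-3-methyl-2-(3,4,5-trimethoxyphenyl)-2,3-dihydro-1-benzofuran-5-yl]methanol | OCc1cc(OC)c2c(c1)[C@@H](C)[C@H](c1cc(OC)c(OC)c(OC)c1)O2 | intermediate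
16 | (2R,3R)-7-methoxy-3-methyl-2-(3,4,5-trimethoxyphenyl)-2,3-dihydro-1-benzofuran-5-carbaldehyde | O=Cc1cc(OC)c2c(c1)[C@@H](C)[C@H](c1cc(OC)c(OC)c(OC)c1)O2 | intermediate
17 | 5-(ethanesulfonyl)-1-phenyl-1H-tetrazole | CCS(=O)(=O)c1nnnn1-c1ccccc1 | starting material
18 | (2R,3R)-7-methoxy-3-methyl-5-[(1E)-prop-1-en-1-yl]-2-(3,4,5-trimethoxyphenyl)-2,3-dihydro-1-benzofuran | C/C=C/c1cc(OC)c2c(c1)[C@@H](C)[C@H](c1cc(OC)c(OC)c(OC)c1)O2 | target

**Step count**

Total: 10 steps. Longest linear sequence: 10 steps (1 to 18).

**Steps most likely to fail**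

1. Step 6 (gold cycloisomerisation). What may go wrong: hydration of the gold-activated ynol ether by traces of water, thermal loss of ketene from the secondary benzylic ynol ether before it cyclises, or capture of the activated alkyne by the trimethoxyphenyl ring in place of the furan. Fallback, setting out from 4 and returning at 16: ring A is bought ready-made and ring B is closed through a C–O bond. 5-Bromovanillin is protected with MOMCl/i-Pr2NEt to 3-bromo-5-methoxy-4-(methoxymethoxy)benzaldehyde F1 and then with HC(OMe)3/PPTS in MeOH to the dimethyl acetal 1-bromo-5-(dimethoxymethyl)-3-methoxy-2-(methoxymethoxy)benzene F2. α-Arylation of 4 with F2 under the conditions of step 3 should give the racemic α-aryl ketone F3, and hydrogenation as in step 4 the (1R,2R)-alcohol F4. TsOH in wet MeCN then removes the MOM group and the acetal and ionises the benzylic alcohol. The freed phenol should close ring B on the cation trans to the C3 methyl group, giving aldehyde 16 with C3 fixed by the hydrogenation.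

2. Step 3 (α-arylation). What may go wrong: slow oxidative addition together with base-induced decomposition or protodebromination of the electron-rich 2-bromofuran, so that the enolate coupling stalls. Fallback, setting out from 3 and 4 and returning at 5: the polarity of the coupling is reversed. Ketone 4 is brominated with CuBr2 in EtOAc/CHCl3 to rac-2-bromo-1-(3,4,5-trimethoxyphenyl)propan-1-one F5. Bromofuran 3 is converted with n-BuLi (THF, −78 °C) into [4-({[tert-butyl(dimethyl)silyl]oxy}methyl)furan-2-yl]lithium F6 and with ZnCl2 into the corresponding furylzinc chloride F7. A Negishi coupling of F5 with F7, catalysed by NiCl2·glyme and a pybox ligand (a divalent nickel precatalyst; glyme/THF, −30 °C), needs no alkoxide base and should give 5.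

3. Step 4 (dynamic kinetic hydrogenation). What may go wrong: epimerisation of the α-centre lagging behind reduction, or weak matching of catalyst and substrate control, leading to poor diastereo- and enantioselectivity. Fallback, setting out from 5 and returning at 6: reagent control at the carbonyl only, then separation and recycling. Corey–Bakshi–Shibata reduction of racemic 5 with Me-CBS (enantiomer chosen for the C1 configuration of 6) and BH3·SMe2 should give the R carbinol from both ketone enantiomers, that is 6 and its (1R,2R)-diastereomer F8, which are separated by chromatography. F8 is oxidised with Dess–Martin periodinane to the (S)-ketone F9, which DBU equilibrates to racemic 5 for another pass.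

**Further compounds**

F1 | step 6 | 3-bromo-5-methoxy-4-(methoxymethoxy)benzaldehyde | COCOc1c(Br)cc(C=O)cc1OC
F2 | step 6 | 1-bromo-5-(dimethoxymethyl)-3-methoxy-2-(methoxymethoxy)benzene | COCOc1c(Br)cc(C(OC)OC)cc1OC
F3 | step 6 | rac-2-[5-(dimethoxymethyl)-3-methoxy-2-(methoxymethoxy)phenyl]-1-(3,4,5-trimethoxyphenyl)propan-1-one | CC(c1cc(C(OC)OC)cc(OC)c1OCOC)C(=O)c1cc(OC)c(OC)c(OC)c1
F4 | step 6 | (1R,2R)-2-[5-(dimethoxymethyl)-3-methoxy-2-(methoxymethoxy)phenyl]-1-(3,4,5-trimethoxyphenyl)propan-1-ol | C[C@H](c1cc(C(OC)OC)cc(OC)c1OCOC)[C@@H](O)c1cc(OC)c(OC)c(OC)c1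
F5 | step 3 | rac-2-bromo-1-(3,4,5-trimethoxyphenyl)propan-1-one | CC(Br)C(=O)c1cc(OC)c(OC)c(OC)c1
F6 | step 3 | [4-({[tert-butyl(dimethyl)silyl]oxy}methyl)furan-2-yl]lithium | CC(C)(C)[Si](C)(C)OCc1coc([Li])c1
F7 | step 3 | [4-({[tert-butyl(dimethyl)silyl]oxy}methyl)furan-2-yl]zinc chloride | CC(C)(C)[Si](C)(C)OCc1coc([Zn]Cl)c1
F8 | step 4 | (1R,2R)-2-[4-({[tert-butyl(dimethyl)silyl]oxy}methyl)furan-2-yl]-1-(3,4,5-trimethoxyphenyl)propan-1-ol | C[C@@H](c1cc(CO[Si](C)(C)C(C)(C)C)co1)[C@@H](O)c1cc(OC)c(OC)c(OC)c1
F9 | step 4 | (2S)-2-[4-({[tert-butyl(dimethyl)silyl]oxy}methyl)furan-2-yl]-1-(3,4,5-trimethoxyphenyl)propan-1-one | C[C@@H](c1cc(CO[Si](C)(C)C(C)(C)C)co1)C(=O)c1cc(OC)c(OC)c(OC)c1
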